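At early times the readings told me little. The south-west run fell from 0.8% at 0.500 min to 0.4% at 1.00 min, a drop smaller than the scatter of 0.5 percentage points, so I leaned on the last reading of each run.

| flask | starting material | reagent in the second phase | remark | time | volume of the second phase over the first |
|---|---|---|---|---|---|
| east | 0.75 M | 1.42 M | run made earlier |  |  |
| south-west | 3 M | 1.42 M | run made earlier |  |  |
| flask | 1.5 M | 1.42 M |  | 10 min | 1.0 |

| run | time / min | target / % |
|---|---|---|
| east | 1.50 | 0.9 |
| east | 3.00 | 2.8 |
| east | 5.00 | 4.1 |
| east | 6.00 | 5.5 |
| south-west | 0.500 | 0.8 |
| south-west | 1.00 | 0.4 |
| south-west | 2.50 | 1.4 |
| south-west | 6.00 | 4.2 |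

(scatter of a reading: 0.5 percentage points)

- in the second phase: reagent in the second phase; everything else is in the first
- charges count per volume of the first phase; a concentration in a rate is the amount of a species over the volume of its own phase; every rate counts per litre of the first phase
- the earlier runs hold the two phases in the same ratio of volumes as the flask asked about

- birch: doubling the amount of reagent in the second phase, all else as stated
- cedar: doubling the transfer coefficient of the reagent in the second phase, all else as stated

* target at 10 min, in percent of the starting material charged
* the change that raises the amount of target at 10 min, in percent of the starting material charged most ("none" if none brings more than 2 percentage points) (birch / cedar / none)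
* amount of target at 10 min, in percent of the starting material charged, after birch

I worked with the fraction of starting material left, f, counted as one minus the target share, and defined k by f = exp(−kt). The last readings gave k = 0.00943 min⁻¹ in the east run and 0.00715 min⁻¹ in the south-west run. The charge differed by a factor of 4.00 and k by 1.32, so I treated the percent yield as nearly independent of the charge. Their mean, an empirical apparent constant k_m, is 0.00829 min⁻¹, read at the reagent charge of 1.42 M that both runs shared. For the flask, at 1.5 M, this gave 7.96% at 10 min.

The weak link was that each k rested on one reading. Carrying the scatter through the mean of the two, and then out to 10 min, put 0.59 points on my figure.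

The forecast stood lower, at 7.5%, on a reaction “nearly first order in starting material”. It chose birch, with 14.2% after that change.

The flask gave 8.50%. The best change was birch, worth 3.4 points against 0.62 points for cedar, and it gave 11.9%.

    2 reagent in the reaction phase → self-condensation product (k = 2.18 × 10⁻⁴ M⁻¹ s⁻¹)
    reagent in the reaction phase + target → over-reacted product (k = 0.00172 M⁻¹ s⁻¹)
    reagent in the reaction phase ⇌ reagent in the second phase, rate k3*([reagent in the reaction phase] - [reagent in the second phase]/K3) per volume of the first phase (partition coefficient = 0.660, kL = 0.00335 s⁻¹)
    starting material + reagent in the reaction phase → target (k = 3.43 × 10⁻⁴ M⁻¹ s⁻¹)

The forecast's three answers held within their margins. The same k_m applied to the neighbouring flask, read at 2.5 min, gives 2.05% of target. That neighbour gave 1.74%, which is less, with 98.2% of the starting material left and reagent in the reaction phase at 0.580 M.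

All runs come from a simulation for an exercise; noise was put on by code.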